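The plan rests on disconnecting the C4–C5 bond (target numbering, 2,7-dioxabicyclo[4.2.2]decane) of the eight-membered oxocane ring C1–O2–C3–C4–C5–C6–C10–C9. An intramolecular Nozaki–Hiyama–Kishi addition closes this ring in one operation from an open-chain dialkyl ether that carries a (Z)-vinyl iodide (C5) and an α-alkoxy aldehyde (C4). The step exploits the 1,3-relationship between the C4 bromomethine and the C6–O7 carbon: after oxidation the C4 carbonyl makes C6 the β-carbon of a cis-enone, so the C8 hydroxyl closes the oxane ring (C1–C9–C10–C6–O7–C8) by transannular oxa-Michael addition. Both bromides then arise by double inversion of the C4,C10-diol.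

Key step: step 13

Remark: atom labels C1–C10, O2 and O7 are those of the target's 2,7-dioxabicyclo[4.2.2]decane core (C3 ethyl, C4 and C10 bromine, C8 side chain); (2R,2'R)-2,2'-bioxirane (D-diepoxybutane) is assumed to be purchasable as the single enantiomer.

Step 1
Reactants: 1 (2R,2'R)-2,2'-bioxirane
Product: 2 (1R)-1-[(2R)-oxiran-2-yl]but-3-en-1-ol
Conditions: CH2=CHMgBr (1 equiv), CuI (10 mol%), THF, −40 °C; aq NH4Cl
Reagents that add atoms: vinylmagnesium bromide C=C[Mg]Br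
Why: Copper-catalysed Grignard opening of one terminal epoxide (SN2 at CH2) leaves both stereocentres untouched, and one equivalent of reagent on the C2-symmetric bis-epoxide should give mainly the mono-adduct, so the future C8 and C1 are taken from the starting material.

Step 2
Reactants: 2 (1R)-1-[(2R)-oxiran-2-yl]but-3-en-1-ol
Product: 3 (2R)-2-{(1R)-1-[(4-methoxybenzyl)oxy]but-3-en-1-yl}oxirane
Conditions: NaH, 4-methoxybenzyl chloride, n-Bu4NI (cat.), THF–DMF, 0 °C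
Reagents that add atoms: 4-methoxybenzyl chloride COc1ccc(CCl)cc1
Why: Williamson etherification of the sodium alkoxide masks the future O7 as a PMB ether that withstands all steps up to its oxidative removal in step 15.

Step 3
Reactants: 3 (2R)-2-{(1R)-1-[(4-methoxybenzyl)oxy]but-3-en-1-yl}oxirane; 4 1,3-dithiane
Product: 6 (2R,3R)-1-(1,3-dithian-2-yl)-3-[(4-methoxybenzyl)oxy]hex-5-en-2-ol, via 2-lithio-1,3-dithiane 5 (not isolated)
Conditions: n-BuLi, THF, −30 °C; then 3, −20 °C to rt; aq NH4Cl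
Reagents that add atoms: none
Why: Corey–Seebach umpolung, in which the dithiane anion opens the epoxide at its CH2 terminus, installs the future C10 as a masked aldehyde and leaves the C1 hydroxyl (future O2) as the only free OH.

Step 4
Reactants: 7 ethyl (2S)-2-hydroxybutanoate
Product: 8 ethyl (2S)-2-{[(trifluoromethyl)sulfonyl]oxy}butanoate
Conditions: Tf2O, 2,6-lutidine, CH2Cl2, −78 °C
Reagents that add atoms: trifluoromethanesulfonic anhydride O=S(=O)(OS(=O)(=O)C(F)(F)F)C(F)(F)F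
Why: O-Triflation with retention turns the α-hydroxy ester into a reactive SN2 electrophile without touching the stereocentre.

Step 5
Reactants: 6 (2R,3R)-1-(1,3-dithian-2-yl)-3-[(4-methoxybenzyl)oxy]hex-5-en-2-ol; 8 ethyl (2S)-2-{[(trifluoromethyl)sulfonyl]oxy}butanoate
Product: 9 ethyl (2R)-2-{[(2R,3R)-1-(1,3-dithian-2-yl)-3-[(4-methoxybenzyl)oxy]hex-5-en-2-yl]oxy}butanoate
Conditions: NaH, THF, 0 °C; then 8, −20 °C to rt
Reagents that add atoms: none
Why: Williamson-type SN2 displacement of the α-ester triflate by the secondary alkoxide proceeds with inversion, so the (S)-triflate should give the (R)-configured C3 and the O2 ether link in one step.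

Step 6
Reactants: 9 ethyl (2R)-2-{[(2R,3R)-1-(1,3-dithian-2-yl)-3-[(4-methoxybenzyl)oxy]hex-5-en-2-yl]oxy}butanoate
Product: 10 ethyl (2R)-2-{[(3R,4R)-4-[(4-methoxybenzyl)oxy]-1-oxohept-6-en-3-yl]oxy}butanoate
Conditions: MeI, CaCO3, MeCN–H2O (9:1), 45 °C
Reagents that add atoms: water O
Why: S-Methylation and hydrolysis of the dithiane (Corey–Seebach unmasking) releases the aldehyde under near-neutral conditions that spare ester, PMB ether and alkene.

Step 7
Reactants: 10 ethyl (2R)-2-{[(3R,4R)-4-[(4-methoxybenzyl)oxy]-1-oxohept-6-en-3-yl]oxy}butanoate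
Product: 11 ethyl (2R)-2-{[(5R,6R)-3-hydroxy-6-[(4-methoxybenzyl)oxy]non-8-en-1-yn-5-yl]oxy}butanoate (both C-3 epimers)
Conditions: HC≡CMgBr, THF, −78 to −40 °C; aq NH4Cl
Reagents that add atoms: ethynylmagnesium bromide C#C[Mg]Br
Why: 1,2-Addition of the alkynyl Grignard reagent to the aldehyde at low temperature, where the ester does not react, brings in C5 and C6; the carbinol configuration is irrelevant because it is oxidised in step 8.

Step 8
Reactants: 11 ethyl (2R)-2-{[(5R,6R)-3-hydroxy-6-[(4-methoxybenzyl)oxy]non-8-en-1-yn-5-yl]oxy}butanoate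
Product: 12 ethyl (2R)-2-{[(5R,6R)-6-[(4-methoxybenzyl)oxy]-3-oxonon-8-en-1-yn-5-yl]oxy}butanoate
Conditions: Dess–Martin periodinane, CH2Cl2, 0 °C to rt
Reagents that add atoms: none
Why: Dess–Martin oxidation of the propargylic alcohol gives the terminal ynone under neutral conditions.

Step 9
Reactants: 12 ethyl (2R)-2-{[(5R,6R)-6-[(4-methoxybenzyl)oxy]-3-oxonon-8-en-1-yn-5-yl]oxy}butanoate
Product: 13 ethyl (2R)-2-{[(1Z,5R,6R)-1-iodo-6-[(4-methoxybenzyl)oxy]-3-oxonona-1,8-dien-5-yl]oxy}butanoate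
Conditions: NaI, AcOH, rt
Reagents that add atoms: sodium iodide [Na+].[I-]
Why: Conjugate hydroiodination of the ynone by anti addition of HI should give the (Z)-β-iodoenone and thereby the cis geometry that the eight-membered ring requires.

Step 10
Reactants: 13 ethyl (2R)-2-{[(1Z,5R,6R)-1-iodo-6-[(4-methoxybenzyl)oxy]-3-oxonona-1,8-dien-5-yl]oxy}butanoate
Product: 14 ethyl (2R)-2-{[(1Z,3R,5R,6R)-3-hydroxy-1-iodo-6-[(4-methoxybenzyl)oxy]nona-1,8-dien-5-yl]oxy}butanoate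
Conditions: (S)-Me-CBS oxazaborolidine (20 mol%), catecholborane, toluene, −78 °C
Reagents that add atoms: none
Why: Corey–Bakshi–Shibata reduction, in which the iodovinyl group acts as the large substituent, should deliver hydride under catalyst control to give the (R)-allylic alcohol (future C10), with catecholborane at −78 °C leaving the terminal alkene and ester untouched.

Step 11
Reactants: 14 ethyl (2R)-2-{[(1Z,3R,5R,6R)-3-hydroxy-1-iodo-6-[(4-methoxybenzyl)oxy]nona-1,8-dien-5-yl]oxy}butanoate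
Product: 15 ethyl (2R)-2-{[(1Z,3R,5R,6R)-3-[(tert-butyldimethylsilyl)oxy]-1-iodo-6-[(4-methoxybenzyl)oxy]nona-1,8-dien-5-yl]oxy}butanoate
Conditions: TBSOTf, 2,6-lutidine, CH2Cl2, −78 °C
Reagents that add atoms: tert-butyldimethylsilyl trifluoromethanesulfonate CC(C)(C)[Si](C)(C)OS(=O)(=O)C(F)(F)F
Why: Silylation of the allylic alcohol with the silyl triflate protects the C10 oxygen through the ring-forming steps.

Step 12
Reactants: 15 ethyl (2R)-2-{[(1Z,3R,5R,6R)-3-[(tert-butyldimethylsilyl)oxy]-1-iodo-6-[(4-methoxybenzyl)oxy]nona-1,8-dien-5-yl]oxy}butanoate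
Product: 16 (2R)-2-{[(1Z,3R,5R,6R)-3-[(tert-butyldimethylsilyl)oxy]-1-iodo-6-[(4-methoxybenzyl)oxy]nona-1,8-dien-5-yl]oxy}butanal
Conditions: i-Bu2AlH, CH2Cl2, −78 °C; Rochelle salt work-up
Reagents that add atoms: none
Why: Partial reduction of the α-alkoxy ester stops at the aldehyde because the chelated aluminium hemiacetal survives at −78 °C until work-up.

Step 13
Reactants: 16 (2R)-2-{[(1Z,3R,5R,6R)-3-[(tert-butyldimethylsilyl)oxy]-1-iodo-6-[(4-methoxybenzyl)oxy]nona-1,8-dien-5-yl]oxy}butanal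
Product: 17 (2R,4Z,6R,8R)-6-[(tert-butyldimethylsilyl)oxy]-2-ethyl-8-{(1R)-1-[(4-methoxybenzyl)oxy]but-3-en-1-yl}-3,6,7,8-tetrahydro-2H-oxocin-3-ol (both C-3 epimers)
Conditions: CrCl2 (10 equiv), NiCl2 (1 mol% of Cr), DMSO–THF, rt, 0.003 M, slow addition of 16
Reagents that add atoms: none
Why: CrCl2 reduces NiCl2 to zerovalent nickel, which inserts into the C–I bond; transmetalation gives an alkenylchromium species (trivalent chromium) with retention of the Z geometry, and this adds to the aldehyde carbonyl to form the C4–C5 bond. The closest known reaction type is the intramolecular Nozaki–Hiyama–Kishi coupling used to close eight-membered and larger rings. The oxocene ring closes in an 8-exo-trig mode with the carbonyl oxygen exocyclic. The new C4 carbinol centre is not controlled and need not be, since it is oxidised in step 14 and reset in step 16. The step needs chemoselectivity for the aldehyde and cyclisation over oligomerisation: the organochromium reagent tolerates the silyl ether, PMB ether, terminal alkene and the epimerisable α-alkoxy aldehyde, and high dilution together with the cis-alkene and the gauche ether oxygen pre-organises the chain for ring closure.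

Step 14
Reactants: 17 (2R,4Z,6R,8R)-6-[(tert-butyldimethylsilyl)oxy]-2-ethyl-8-{(1R)-1-[(4-methoxybenzyl)oxy]but-3-en-1-yl}-3,6,7,8-tetrahydro-2H-oxocin-3-ol
Product: 18 (2R,4Z,6R,8R)-6-[(tert-butyldimethylsilyl)oxy]-2-ethyl-8-{(1R)-1-[(4-methoxybenzyl)oxy]but-3-en-1-yl}-7,8-dihydro-2H-oxocin-3(6H)-one
Conditions: Dess–Martin periodinane, CH2Cl2, rt
Reagents that add atoms: none
Why: Dess–Martin oxidation converges both carbinol epimers on one cis-enone and makes C6 the electrophilic β-carbon.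

Step 15
Reactants: 18 (2R,4Z,6R,8R)-6-[(tert-butyldimethylsilyl)oxy]-2-ethyl-8-{(1R)-1-[(4-methoxybenzyl)oxy]but-3-en-1-yl}-7,8-dihydro-2H-oxocin-3(6H)-one
Product: 20 (1R,3R,6S,8R,10R)-10-[(tert-butyldimethylsilyl)oxy]-3-ethyl-8-(prop-2-en-1-yl)-2,7-dioxabicyclo[4.2.2]decan-4-one, via hydroxy enone 19 (not isolated)
Conditions: DDQ, CH2Cl2–pH 7 buffer, 0 °C; then CSA (cat.), CH2Cl2, rt
Reagents that add atoms: none
Why: Oxidative PMB cleavage by DDQ frees the C8 hydroxyl, which adds in an acid-catalysed transannular 6-exo-trig oxa-Michael reaction to C6; only the cis-bridged boat-shaped oxane can form, so the fixed C1 and C8 centres set C6 as S.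

Step 16
Reactants: 20 (1R,3R,6S,8R,10R)-10-[(tert-butyldimethylsilyl)oxy]-3-ethyl-8-(prop-2-en-1-yl)-2,7-dioxabicyclo[4.2.2]decan-4-one
Product: 21 (1R,3R,4R,6S,8R,10R)-10-[(tert-butyldimethylsilyl)oxy]-3-ethyl-8-(prop-2-en-1-yl)-2,7-dioxabicyclo[4.2.2]decan-4-ol
Conditions: LiBH(s-Bu)3, THF, −78 °C; aq NH4Cl
Reagents that add atoms: none
Why: The bulky trialkylborohydride attacks the C4 ketone from the face opposite the adjacent C3 ethyl group and the C8 side chain (steric approach control), which should give the (4R)-alcohol cis to the ethyl group.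

Step 17
Reactants: 21 (1R,3R,4R,6S,8R,10R)-10-[(tert-butyldimethylsilyl)oxy]-3-ethyl-8-(prop-2-en-1-yl)-2,7-dioxabicyclo[4.2.2]decan-4-ol
Product: 22 (1R,3R,4R,6S,8R,10R)-3-ethyl-8-(prop-2-en-1-yl)-2,7-dioxabicyclo[4.2.2]decane-4,10-diol
Conditions: n-Bu4NF, THF, rt
Reagents that add atoms: none
Why: Fluoride-mediated desilylation releases the C10 hydroxyl without affecting the ethers.

Step 18
Reactants: 22 (1R,3R,4R,6S,8R,10R)-3-ethyl-8-(prop-2-en-1-yl)-2,7-dioxabicyclo[4.2.2]decane-4,10-diol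
Product: 23 (1R,3R,4S,6S,8R,10S)-4,10-dibromo-3-ethyl-8-(prop-2-en-1-yl)-2,7-dioxabicyclo[4.2.2]decane
Conditions: CBr4, (n-C8H17)3P, toluene, 70 °C
Reagents that add atoms: carbon tetrabromide BrC(Br)(Br)Br
Why: Double Appel reaction, in which each alkoxyphosphonium ion is displaced by bromide in an SN2 step with inversion, should convert the (4R,10R)-diol into the (4S,10S)-dibromide.

Step 19
Reactants: 23 (1R,3R,4S,6S,8R,10S)-4,10-dibromo-3-ethyl-8-(prop-2-en-1-yl)-2,7-dioxabicyclo[4.2.2]decane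
Product: 24 (2E)-4-[(1R,3R,4S,6S,8R,10S)-4,10-dibromo-3-ethyl-2,7-dioxabicyclo[4.2.2]decan-8-yl]but-2-enal
Conditions: crotonaldehyde (5 equiv), second-generation Grubbs catalyst RuCl2(=CHPh)(PCy3)(SIMes) (5 mol%), CH2Cl2, 40 °C
Reagents that add atoms: (E)-but-2-enal C/C=C/C=O
Why: Olefin cross-metathesis of the terminal alkene with crotonaldehyde should give the (E)-enal under thermodynamic control with loss of propene.

Step 20
Reactants: 24 (2E)-4-[(1R,3R,4S,6S,8R,10S)-4,10-dibromo-3-ethyl-2,7-dioxabicyclo[4.2.2]decan-8-yl]but-2-enal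
Product: 25 (1R,3R,4S,6S,8R,10S)-4,10-dibromo-3-ethyl-8-[(2E)-pent-2-en-4-yn-1-yl]-2,7-dioxabicyclo[4.2.2]decane
Conditions: Me3SiCHN2, i-Pr2NLi, THF, −78 °C to rt
Reagents that add atoms: (trimethylsilyl)diazomethane C[Si](C)(C)C=[N+]=[N-]
Why: Colvin rearrangement (addition of lithiated trimethylsilyldiazomethane, Peterson-type elimination and 1,2-hydrogen shift of the alkylidene carbene) converts the enal into the terminal (E)-enyne at low temperature without disturbing the secondary bromides.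

Compound list
1 | (2R,2'R)-2,2'-bioxirane | C1O[C@H]1[C@H]1CO1 | starting material
2 | (1R)-1-[(2R)-oxiran-2-yl]but-3-en-1-ol | C=CC[C@@H](O)[C@H]1CO1 | intermediate
3 | (2R)-2-{(1R)-1-[(4-methoxybenzyl)oxy]but-3-en-1-yl}oxirane | C=CC[C@@H](OCc1ccc(OC)cc1)[C@H]1CO1 | intermediate
4 | 1,3-dithiane | C1CSCSC1 | starting material
5 | 2-lithio-1,3-dithiane | [Li]C1SCCCS1 | intermediate
6 | (2R,3R)-1-(1,3-dithian-2-yl)-3-[(4-methoxybenzyl)oxy]hex-5-en-2-ol | C=CC[C@@H](OCc1ccc(OC)cc1)[C@H](O)CC1SCCCS1 | intermediate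
7 | ethyl (2S)-2-hydroxybutanoate | CC[C@H](O)C(=O)OCC | starting material
8 | ethyl (2S)-2-{[(trifluoromethyl)sulfonyl]oxy}butanoate | CC[C@H](OS(=O)(=O)C(F)(F)F)C(=O)OCC | intermediate
9 | ethyl (2R)-2-{[(2R,3R)-1-(1,3-dithian-2-yl)-3-[(4-methoxybenzyl)oxy]hex-5-en-2-yl]oxy}butanoate | C=CC[C@@H](OCc1ccc(OC)cc1)[C@H](O[C@H](CC)C(=O)OCC)CC1SCCCS1 | intermediate
10 | ethyl (2R)-2-{[(3R,4R)-4-[(4-methoxybenzyl)oxy]-1-oxohept-6-en-3-yl]oxy}butanoate | C=CC[C@@H](OCc1ccc(OC)cc1)[C@H](O[C@H](CC)C(=O)OCC)CC=O | intermediate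
11 | ethyl (2R)-2-{[(5R,6R)-3-hydroxy-6-[(4-methoxybenzyl)oxy]non-8-en-1-yn-5-yl]oxy}butanoate (C-3 epimers) | C=CC[C@@H](OCc1ccc(OC)cc1)[C@H](O[C@H](CC)C(=O)OCC)CC(O)C#C | intermediate
12 | ethyl (2R)-2-{[(5R,6R)-6-[(4-methoxybenzyl)oxy]-3-oxonon-8-en-1-yn-5-yl]oxy}butanoate | C=CC[C@@H](OCc1ccc(OC)cc1)[C@H](O[C@H](CC)C(=O)OCC)CC(=O)C#C | intermediate
13 | ethyl (2R)-2-{[(1Z,5R,6R)-1-iodo-6-[(4-methoxybenzyl)oxy]-3-oxonona-1,8-dien-5-yl]oxy}butanoate | C=CC[C@@H](OCc1ccc(OC)cc1)[C@H](O[C@H](CC)C(=O)OCC)CC(=O)/C=C\I | intermediate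
14 | ethyl (2R)-2-{[(1Z,3R,5R,6R)-3-hydroxy-1-iodo-6-[(4-methoxybenzyl)oxy]nona-1,8-dien-5-yl]oxy}butanoate | C=CC[C@@H](OCc1ccc(OC)cc1)[C@H](O[C@H](CC)C(=O)OCC)C[C@@H](O)/C=C\I | intermediate
15 | ethyl (2R)-2-{[(1Z,3R,5R,6R)-3-[(tert-butyldimethylsilyl)oxy]-1-iodo-6-[(4-methoxybenzyl)oxy]nona-1,8-dien-5-yl]oxy}butanoate | C=CC[C@@H](OCc1ccc(OC)cc1)[C@H](O[C@H](CC)C(=O)OCC)C[C@@H](O[Si](C)(C)C(C)(C)C)/C=C\I | intermediate
16 | (2R)-2-{[(1Z,3R,5R,6R)-3-[(tert-butyldimethylsilyl)oxy]-1-iodo-6-[(4-methoxybenzyl)oxy]nona-1,8-dien-5-yl]oxy}butanal | C=CC[C@@H](OCc1ccc(OC)cc1)[C@H](O[C@H](CC)C=O)C[C@@H](O[Si](C)(C)C(C)(C)C)/C=C\I | intermediate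
17 | (2R,4Z,6R,8R)-6-[(tert-butyldimethylsilyl)oxy]-2-ethyl-8-{(1R)-1-[(4-methoxybenzyl)oxy]but-3-en-1-yl}-3,6,7,8-tetrahydro-2H-oxocin-3-ol (C-3 epimers) | C=CC[C@@H](OCc1ccc(OC)cc1)[C@H]1C[C@@H](O[Si](C)(C)C(C)(C)C)/C=C\C(O)[C@@H](CC)O1 | intermediate
18 | (2R,4Z,6R,8R)-6-[(tert-butyldimethylsilyl)oxy]-2-ethyl-8-{(1R)-1-[(4-methoxybenzyl)oxy]but-3-en-1-yl}-7,8-dihydro-2H-oxocin-3(6H)-one | C=CC[C@@H](OCc1ccc(OC)cc1)[C@H]1C[C@@H](O[Si](C)(C)C(C)(C)C)/C=C\C(=O)[C@@H](CC)O1 | intermediate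
19 | (2R,4Z,6R,8R)-6-[(tert-butyldimethylsilyl)oxy]-2-ethyl-8-[(1R)-1-hydroxybut-3-en-1-yl]-7,8-dihydro-2H-oxocin-3(6H)-one | C=CC[C@@H](O)[C@H]1C[C@@H](O[Si](C)(C)C(C)(C)C)/C=C\C(=O)[C@@H](CC)O1 | intermediate
20 | (1R,3R,6S,8R,10R)-10-[(tert-butyldimethylsilyl)oxy]-3-ethyl-8-(prop-2-en-1-yl)-2,7-dioxabicyclo[4.2.2]decan-4-one | C=CC[C@H]1O[C@H]2CC(=O)[C@@H](CC)O[C@@H]1C[C@H]2O[Si](C)(C)C(C)(C)C | intermediate
21 | (1R,3R,4R,6S,8R,10R)-10-[(tert-butyldimethylsilyl)oxy]-3-ethyl-8-(prop-2-en-1-yl)-2,7-dioxabicyclo[4.2.2]decan-4-ol | C=CC[C@H]1O[C@H]2C[C@@H](O)[C@@H](CC)O[C@@H]1C[C@H]2O[Si](C)(C)C(C)(C)C | intermediate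
22 | (1R,3R,4R,6S,8R,10R)-3-ethyl-8-(prop-2-en-1-yl)-2,7-dioxabicyclo[4.2.2]decane-4,10-diol | C=CC[C@H]1O[C@H]2C[C@@H](O)[C@@H](CC)O[C@@H]1C[C@H]2O | intermediate
23 | (1R,3R,4S,6S,8R,10S)-4,10-dibromo-3-ethyl-8-(prop-2-en-1-yl)-2,7-dioxabicyclo[4.2.2]decane | C=CC[C@H]1O[C@H]2C[C@H](Br)[C@@H](CC)O[C@@H]1C[C@@H]2Br | intermediate
24 | (2E)-4-[(1R,3R,4S,6S,8R,10S)-4,10-dibromo-3-ethyl-2,7-dioxabicyclo[4.2.2]decan-8-yl]but-2-enal | O=C/C=C/C[C@H]1O[C@H]2C[C@H](Br)[C@@H](CC)O[C@@H]1C[C@@H]2Br | intermediate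
25 | (1R,3R,4S,6S,8R,10S)-4,10-dibromo-3-ethyl-8-[(2E)-pent-2-en-4-yn-1-yl]-2,7-dioxabicyclo[4.2.2]decane | C#C/C=C/C[C@H]1O[C@H]2C[C@H](Br)[C@@H](CC)O[C@@H]1C[C@@H]2Br | target

Total step count: 20. Longest linear sequence: 19 steps (steps 1–3 and 5–20; step 4 is a one-step side branch).

Steps most likely to fail

Step 15 (transannular oxa-Michael addition). The conjugate addition is reversible and the strained bridged adduct may not be favoured over the open enone or a hemiketal; prolonged acid could also epimerise C3 next to the ketone. The oxane ring would then be closed irreversibly before the ketone is made. Setting out from carbinol 17, DDQ removes the PMB group to give (2R,4Z,6R,8R)-6-[(tert-butyldimethylsilyl)oxy]-2-ethyl-8-[(1R)-1-hydroxybut-3-en-1-yl]-3,6,7,8-tetrahydro-2H-oxocin-3-ol F2. N-Iodosuccinimide then effects 6-exo iodoetherification of the C8 hydroxyl onto C6 of the cis-alkene to give 10-[(tert-butyldimethylsilyl)oxy]-3-ethyl-5-iodo-8-(prop-2-en-1-yl)-2,7-dioxabicyclo[4.2.2]decan-4-ol F3. Radical deiodination with n-Bu3SnH and AIBN gives 10-[(tert-butyldimethylsilyl)oxy]-3-ethyl-8-(prop-2-en-1-yl)-2,7-dioxabicyclo[4.2.2]decan-4-ol as its C4 epimers F4, and Dess–Martin oxidation returns to the route at ketone 20.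

Step 18 (double bromination). Substitution at the two hindered carbinols next to the ring oxygens may be slow or incomplete, and elimination or participation of a ring oxygen (retention or ring contraction) may compete. The inversion would then be run on an isolated sulfonate. Setting out from diol 22, ClCH2SO2Cl and pyridine give (1R,3R,4R,6S,8R,10R)-3-ethyl-8-(prop-2-en-1-yl)-2,7-dioxabicyclo[4.2.2]decane-4,10-diyl bis(chloromethanesulfonate) F5, and SN2 displacement with n-Bu4NBr in hot toluene returns to the route at dibromide 23.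

Step 13 (Ni/Cr ring closure). Oligomerisation may outrun the eight-membered ring closure, or the vinyl iodide may be lost by protonation. The same C4–C5 bond would then be made anionically. Setting out from ester 15, MeNH(OMe)·HCl and i-PrMgCl give the Weinreb amide (2R)-2-{[(1Z,3R,5R,6R)-3-[(tert-butyldimethylsilyl)oxy]-1-iodo-6-[(4-methoxybenzyl)oxy]nona-1,8-dien-5-yl]oxy}-N-methoxy-N-methylbutanamide F1. Iodine–lithium exchange with t-BuLi at −78 °C under high dilution lets the vinyllithium acylate the amide intramolecularly (Parham-type cyclisation), which returns to the route at enone 18 and bypasses 16 and 17.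

Further compounds
F1 | step 13 | (2R)-2-{[(1Z,3R,5R,6R)-3-[(tert-butyldimethylsilyl)oxy]-1-iodo-6-[(4-methoxybenzyl)oxy]nona-1,8-dien-5-yl]oxy}-N-methoxy-N-methylbutanamide | C=CC[C@@H](OCc1ccc(OC)cc1)[C@H](O[C@H](CC)C(=O)N(C)OC)C[C@@H](O[Si](C)(C)C(C)(C)C)/C=C\I
F2 | step 15 | (2R,4Z,6R,8R)-6-[(tert-butyldimethylsilyl)oxy]-2-ethyl-8-[(1R)-1-hydroxybut-3-en-1-yl]-3,6,7,8-tetrahydro-2H-oxocin-3-ol | C=CC[C@@H](O)[C@H]1C[C@@H](O[Si](C)(C)C(C)(C)C)/C=C\C(O)[C@@H](CC)O1
F3 | step 15 | 10-[(tert-butyldimethylsilyl)oxy]-3-ethyl-5-iodo-8-(prop-2-en-1-yl)-2,7-dioxabicyclo[4.2.2]decan-4-ol (ring configuration of 20) | C=CC[C@H]1O[C@H]2C(I)C(O)[C@@H](CC)O[C@@H]1C[C@H]2O[Si](C)(C)C(C)(C)C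
F4 | step 15 | 10-[(tert-butyldimethylsilyl)oxy]-3-ethyl-8-(prop-2-en-1-yl)-2,7-dioxabicyclo[4.2.2]decan-4-ol (C4 epimers) | C=CC[C@H]1O[C@H]2CC(O)[C@@H](CC)O[C@@H]1C[C@H]2O[Si](C)(C)C(C)(C)C
F5 | step 18 | (1R,3R,4R,6S,8R,10R)-3-ethyl-8-(prop-2-en-1-yl)-2,7-dioxabicyclo[4.2.2]decane-4,10-diyl bis(chloromethanesulfonate) | C=CC[C@H]1O[C@H]2C[C@@H](OS(=O)(=O)CCl)[C@@H](CC)O[C@@H]1C[C@H]2OS(=O)(=O)CCl
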